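Everything rests on C1, the one atom shared by the cyclopentane, the cycloheptane and the oxepane: it carries both C10 and the aryl ether oxygen. Cutting C1–C10 and O–Ar6 leads back to a C1 cyclopentanone whose C5 cyclopropane (C6/C7) carries a 2-iodoalkene chain and whose C4 carries the C7' fluoroarene. In one operation, iodine–lithium exchange at C10 should add the vinyl carbanion to the C1 ketone (cycloheptane, C1 stereocentre) and the resulting C1 alkoxide should displace fluoride at Ar6 (oxepane). The precursor is assembled from (+)-3-carene and 5-fluororesorcinol; an Ireland–Claisen rearrangement sets C4 and C7'.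

Key step: step 21

Remark on labels: terpenoid carbons are C1 (bears the ether oxygen), C2, C3, C4 (quaternary, methyl C15), C5, C6 and C7 (cyclopropane CH), C8, C9, C10 (with C14), C11 (CMe2); C7' is the benzylic carbon and C8' the next carbon of the isobutyl group; Ar1 (bonded to C7') runs to Ar6 (bears F, later the ether O). "C15 face" and "C7' face" name the two faces of the cyclopentane by the C4 substituent that points to them.

Remark on reagents: LiN(i-Pr)2, BrZnCH2CO2Et and LiC≡CH·H2NCH2CH2NH2 are taken as purchased reagents.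

Remark on step 5: the sense of the reduction assumes that the substituted alkene carbon of the enone acts as the large group towards the oxazaborolidine.

Step 1
Reactants: 1 (+)-3-carene
Product: 3 1-[(1S,3R)-3-(2,2-dimethoxyethyl)-2,2-dimethylcyclopropyl]propan-2-one, via keto aldehyde 2 (not isolated)
Conditions: O3, CH2Cl2/MeOH, −78 °C; Me2S, −78 °C → rt; then p-TsOH (cat.), MeOH, rt
Reagents that add atoms: ozone [O-][O+]=O; methanol CO
Why: Ozonolysis with reductive work-up turns the trisubstituted alkene into a methyl ketone and an aldehyde without touching the cyclopropane centres C6 and C7, and acid-catalysed acetalisation in methanol is selective for the aldehyde.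

Step 2
Reactants: 3 keto acetal; 4 3-chloro-2-methylpropene
Product: 6 1-[(1S,3R)-3-(2,2-dimethoxyethyl)-2,2-dimethylcyclopropyl]-5-methylhex-5-en-2-one, via lithium enolate 5 (not isolated)
Conditions: LiN(i-Pr)2, THF, −78 °C; then 4, n-Bu4NI (cat.), DMPU, −78 → 0 °C
Reagents that add atoms: none
Why: Kinetic enolate alkylation: the amide base at −78 °C deprotonates the methyl group and not the more hindered cyclopropylmethyl CH2, and the iodide-activated allylic chloride installs a masked acetonyl unit.

Step 3
Reactants: 6 methallylated ketone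
Product: 7 1-[(1S,3R)-3-(2,2-dimethoxyethyl)-2,2-dimethylcyclopropyl]hexane-2,5-dione
Conditions: O3, CH2Cl2, −78 °C; Me2S, −78 °C → rt
Reagents that add atoms: ozone [O-][O+]=O
Why: Ozonolysis of the 1,1-disubstituted alkene gives the 1,4-diketone; acetal and cyclopropane are inert to ozone.

Step 4
Reactants: 7 1,4-diketone
Product: 8 2-[(1S,3R)-3-(2,2-dimethoxyethyl)-2,2-dimethylcyclopropyl]-3-methylcyclopent-2-en-1-one
Conditions: KOH, MeOH/H2O, reflux
Reagents that add atoms: none
Why: Intramolecular aldol condensation of a 2,5-diketone under thermodynamic control should give the tetrasubstituted 2-alkyl-3-methylcyclopentenone, as in the classical jasmone-type annulation.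

Step 5
Reactants: 8 cyclopentenone
Product: 9 (1R)-2-[(1S,3R)-3-(2,2-dimethoxyethyl)-2,2-dimethylcyclopropyl]-3-methylcyclopent-2-en-1-ol
Conditions: (S)-2-methyl-CBS-oxazaborolidine (10 mol%), BH3·THF, THF, −20 °C; MeOH
Reagents that add atoms: none
Why: Corey–Bakshi–Shibata reduction, in which the catalyst and not the remote cyclopropane decides the carbonyl face; the (S)-catalyst should give the (1R)-allylic alcohol whose configuration is later relayed to C4.

Step 6
Reactants: 10 5-fluorobenzene-1,3-diol
Product: 11 1-fluoro-3,5-bis(methoxymethoxy)benzene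
Conditions: NaH, DMF, 0 °C; MOMCl, 0 °C → rt
Reagents that add atoms: chloromethyl methyl ether COCCl
Why: Williamson-type O-alkylation of both phenoxides; MOM ethers survive organolithium reagents and later direct ortho-lithiation.

Step 7
Reactants: 11 bis-MOM ether
Product: 12 2-bromo-1-fluoro-3,5-bis(methoxymethoxy)benzene
Conditions: NBS, MeCN, 0 °C
Reagents that add atoms: N-bromosuccinimide O=C1CCC(=O)N1Br
Why: Electrophilic aromatic bromination should go para to one and ortho to the other MOM-oxy group, away from the hindered position between the two oxygens.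

Step 8
Reactants: 12 aryl bromide
Product: 13 ethyl 2-[2-fluoro-4,6-bis(methoxymethoxy)phenyl]acetate
Conditions: BrZnCH2CO2Et, Pd2(dba)3 (2 mol%), XPhos (8 mol%), THF, 60 °C
Reagents that add atoms: (2-ethoxy-2-oxoethyl)zinc bromide CCOC(=O)C[Zn]Br
Why: Negishi-type palladium-catalysed coupling of a Reformatsky reagent (α-arylation of an acetate), which tolerates two ortho substituents when a bulky biarylphosphine is used.

Step 9
Reactants: 13 ethyl arylacetate
Product: 14 2-[2-fluoro-4,6-bis(methoxymethoxy)phenyl]acetic acid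
Conditions: LiOH, THF/MeOH/H2O, rt; 1 M HCl to pH 4, 0 °C
Reagents that add atoms: lithium hydroxide [Li+].[OH-]
Why: Ester saponification; aryl MOM ethers and the aryl fluoride are stable to hydroxide, and the acidification is cold and mild.

Step 10
Reactants: 9 allylic alcohol; 14 arylacetic acid
Product: 15 allylic arylacetate ester
Conditions: DCC, DMAP (cat.), CH2Cl2, 0 °C → rt
Reagents that add atoms: none
Why: Steglich esterification of the hindered secondary allylic alcohol under neutral conditions, which avoids ionisation of the cyclopropyl-stabilised allylic system.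

Step 11
Reactants: 15 allylic arylacetate ester
Product: 18 Claisen acid, via (Z)-silyl ketene acetal 16 (not isolated), via trimethylsilyl ester 17 (not isolated)
Conditions: LiN(i-Pr)2, THF/DMPU, −78 °C; Me3SiCl, −78 °C → rt, then 60 °C; aqueous citric acid (pH 4), 0 °C
Reagents that add atoms: none
Why: Ireland–Claisen rearrangement: the arylacetate should give the (Z)-silyl ketene acetal (aryl cis to OSiMe3), the suprafacial [3,3] shift relays the C1–O configuration to C4 (C7' enters on the face that carried oxygen), and a chair-like transition state, favoured because a boat would eclipse the silyloxy carbon with C5 and its cyclopropyl group and C7' with C15, sets C7'.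

Step 12
Reactants: 18 Claisen acid
Product: 20 C8',C1-diol, via organoborane 19 (not isolated)
Conditions: BH3·THF (excess), THF, 0 °C → rt; then NaOH (aq), H2O2, 0 °C → rt
Reagents that add atoms: hydrogen peroxide OO
Why: Borane reduces the carboxylic acid and hydroborates the trisubstituted C1=C5 alkene in one flask (boron to the less substituted C1, from the C15 face anti to the C7' branch), and alkaline peroxide oxidation gives the diol; both new centres are provisional because C1 is later oxidised and C5 equilibrated.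

Step 13
Reactants: 20 C8',C1-diol
Product: 21 C8' aldehyde
Conditions: TEMPO (10 mol%), PhI(OAc)2, CH2Cl2, rt
Reagents that add atoms: none
Why: Oxoammonium (TEMPO) oxidation is selective for the primary over the hindered secondary alcohol and is non-basic, so C7', now α to the aldehyde, should not epimerise.

Step 14
Reactants: 21 C8' aldehyde
Product: 22 2-methylprop-1-enyl compound
Conditions: i-PrPPh3I, n-BuLi, THF, 0 °C; then 21, −78 °C → rt
Reagents that add atoms: isopropyltriphenylphosphonium iodide CC(C)[P+](c1ccccc1)(c1ccccc1)c1ccccc1.[I-]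
Why: Wittig olefination with a non-stabilised ylide (one further equivalent is taken up by the free C1 hydroxyl) adds the last three carbons of the isobutyl group; the hindered, twisted α-aryl aldehyde is expected to enolise only slowly.

Step 15
Reactants: 22 2-methylprop-1-enyl compound
Product: 23 isobutyl compound
Conditions: H2 (1 atm), PtO2, EtOAc, rt
Reagents that add atoms: none
Why: Catalytic hydrogenation of the only alkene present; the isolated cyclopropane, the aryl fluoride and both kinds of acetal are stable to platinum at one atmosphere in a neutral solvent.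

Step 16
Reactants: 23 isobutyl compound
Product: 25 C9 primary alcohol, via C9 aldehyde 24 (not isolated)
Conditions: 2 M HCl/THF (1:4), rt; NaHCO3 to pH 8; then NaBH4, MeOH, 0 °C
Reagents that add atoms: water O
Why: Mild acid hydrolysis cleaves the dialkyl acetal much faster than the aryl MOM ethers, and borohydride reduction of the freed aldehyde in the same flask gives the primary alcohol.

Step 17
Reactants: 25 C9 primary alcohol
Product: 26 C9 iodide
Conditions: PPh3, I2, imidazole, CH2Cl2, 0 °C
Reagents that add atoms: iodine II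
Why: Appel iodination, selective for the unhindered primary hydroxyl over the hindered secondary C1 hydroxyl.

Step 18
Reactants: 26 C9 iodide
Product: 27 terminal alkyne
Conditions: LiC≡CH·H2NCH2CH2NH2 (3 equiv), DMSO, rt
Reagents that add atoms: lithium acetylide–ethylenediamine [Li]C#C.NCCN
Why: SN2 alkynylation of a primary iodide in DMSO; the C1 alkoxide lies on the face opposite the fluoroarene and cannot attack it.

Step 19
Reactants: 27 terminal alkyne
Product: 29 2-iodoalkene alcohol, via C10 vinylalane 28 (not isolated)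
Conditions: NiCl2(dppp) (3 mol%), i-Bu2AlH (2.3 equiv), THF, 0 °C → rt; then I2, THF, −78 → 0 °C; aqueous potassium sodium tartrate
Reagents that add atoms: iodine II
Why: Nickel-catalysed α-selective (Markovnikov) hydroalumination of the terminal alkyne and iodinolysis with retention give the 2-iodo-1-alkene without acid, so MOM ethers and cyclopropane survive, and iodine alone does not iodinate the arene.

Step 20
Reactants: 29 2-iodoalkene alcohol
Product: 31 iodo ketone (key-step precursor), via C5-epimeric ketone 30 (not isolated)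
Conditions: (COCl)2, DMSO, CH2Cl2, −78 °C; Et3N, −78 → 0 °C; then DBU, rt
Reagents that add atoms: none
Why: Swern oxidation gives the C1 ketone, and base-mediated enolisation then equilibrates C5 so that the cyclopropyl group moves to the C15 face, away from the bulky C7' branch (thermodynamic control).

Step 21
Reactants: 31 iodo ketone (key-step precursor)
Product: 35 pentacyclic C10-methylene bis-MOM ether, via C10 vinyllithium 32 (not isolated), via lithium C1-alkoxide 33 (not isolated), via potassium C1-alkoxide 34 (not isolated)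
Conditions: t-BuLi (2.1 equiv), THF/Et2O, −78 → −20 °C; then KOt-Bu, 18-crown-6, DMPU, −20 → 60 °C
Reagents that add atoms: none
Why: Proposed new method: t-BuLi should exchange the vinylic iodide at −78 °C faster than it adds to the C1 ketone or lithiates the arene, the second equivalent destroys t-BuI, and the C10 vinyllithium adds to C1=O; after the potassium/crown switch the C1 alkoxide attacks Ar6 ipso to fluorine, and the anionic σ-adduct (charge on Ar1, Ar3 and Ar5, with the oxygen-bearing Ar2 and Ar4 withdrawing inductively) expels fluoride. The closest known reaction types are halogen–lithium exchange-initiated intramolecular additions of vinyllithiums to ketones and intramolecular SNAr etherifications of unactivated fluoroarenes by tertiary alkoxides; joining them in one flask to close two seven-membered rings is the untested part. The cycloheptane closes by 7-exo-trig attack on C=O and the oxepane by a seven-membered intramolecular addition–elimination at Ar6. The new stereocentre C1 is controlled by the tether: C10 hangs from C5 through the cis-cyclopropane C6–C7 on the C15 face while the C7' branch shields the other face, so C10 enters on the C15 face, the hydroazulene is cis-fused and the alkoxide ends on the C7' face next to Ar6. The step needs exchange to beat carbonyl addition and addition to beat enolisation, which the iodide, the low temperature and the pre-organised cis-cyclopropane tether should secure; the etherification needs no regiocontrol because only Ar6 carries a leaving group within reach.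

Step 22
Reactants: 35 pentacyclic C10-methylene bis-MOM ether
Product: 36 C10-methyl pentacycle
Conditions: H2 (10 bar), RhCl(PPh3)3 (10 mol%), benzene/EtOH (1:1), 40 °C
Reagents that add atoms: none
Why: Homogeneous hydrogenation with a bulky rhodium catalyst causes neither alkene migration nor hydrogenolysis of the allylic aryl ether, and hydrogen should add to the C10 face anti to the aryloxy group on C1 and to the C11 gem-dimethyl bridge, which places C14 syn to the ether oxygen.

Step 23
Reactants: 36 C10-methyl pentacycle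
Product: 38 Ar3 monoaldehyde, via Ar3 aryllithium 37 (not isolated)
Conditions: n-BuLi, TMEDA, THF, 0 °C; DMF, −78 → 0 °C; NH4Cl (aq)
Reagents that add atoms: N,N-dimethylformamide CN(C)C=O
Why: Directed ortho-lithiation at Ar3, the position flanked by two MOM-oxy groups, and formylation of the aryllithium with DMF.

Step 24
Reactants: 38 Ar3 monoaldehyde
Product: 41 dialdehyde bis-MOM ether, via α-amino alkoxide 39 (not isolated), via Ar5 aryllithium 40 (not isolated)
Conditions: LiN(Me)CH2CH2NMe2 (from MeNHCH2CH2NMe2 and n-BuLi), THF, −20 °C; n-BuLi (3 equiv), −20 °C; DMF, −78 → 0 °C; NH4Cl (aq)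
Reagents that add atoms: N,N-dimethylformamide CN(C)C=O
Why: In situ protection of the aldehyde as an α-amino alkoxide, directed ortho-lithiation at Ar5 (the only remaining ring C–H, between a MOM-oxy group and the ether oxygen) and formylation with DMF; aqueous work-up releases both aldehydes.

Step 25
Reactants: 41 dialdehyde bis-MOM ether
Product: 42 CNP0189833.2 (target)
Conditions: 2 M HCl, MeOH/THF, 40 °C
Reagents that add atoms: none
Why: Acid-catalysed acetal exchange removes both MOM groups, which are activated by hydrogen bonding to the ortho formyl groups, under conditions mild enough for the tertiary alkyl aryl ether and the cyclopropane.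

Compound list

1 | (+)-3-carene | CC1=CC[C@@H]2[C@H](C1)C2(C)C | starting material
2 | keto aldehyde (not isolated): 2-[(1R,3S)-2,2-dimethyl-3-(2-oxopropyl)cyclopropyl]acetaldehyde | CC(=O)C[C@H]1[C@@H](CC=O)C1(C)C | intermediate
3 | 1-[(1S,3R)-3-(2,2-dimethoxyethyl)-2,2-dimethylcyclopropyl]propan-2-one | CC(=O)C[C@H]1[C@@H](CC(OC)OC)C1(C)C | intermediate
4 | 3-chloro-2-methylpropene | C=C(C)CCl | starting material
5 | lithium enolate of 3 on the methyl side (not isolated) | C=C(O[Li])C[C@H]1[C@@H](CC(OC)OC)C1(C)C | intermediate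
6 | 1-[(1S,3R)-3-(2,2-dimethoxyethyl)-2,2-dimethylcyclopropyl]-5-methylhex-5-en-2-one | C=C(C)CCC(=O)C[C@H]1[C@@H](CC(OC)OC)C1(C)C | intermediate
7 | 1-[(1S,3R)-3-(2,2-dimethoxyethyl)-2,2-dimethylcyclopropyl]hexane-2,5-dione | CC(=O)CCC(=O)C[C@H]1[C@@H](CC(OC)OC)C1(C)C | intermediate
8 | 2-[(1S,3R)-3-(2,2-dimethoxyethyl)-2,2-dimethylcyclopropyl]-3-methylcyclopent-2-en-1-one | CC1=C(C(=O)CC1)[C@H]1[C@@H](CC(OC)OC)C1(C)C | intermediate
9 | (1R)-2-[(1S,3R)-3-(2,2-dimethoxyethyl)-2,2-dimethylcyclopropyl]-3-methylcyclopent-2-en-1-ol | O[C@@H]1CCC(C)=C1[C@H]1[C@@H](CC(OC)OC)C1(C)C | intermediate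
10 | 5-fluorobenzene-1,3-diol | Oc1cc(O)cc(F)c1 | starting material
11 | 1-fluoro-3,5-bis(methoxymethoxy)benzene | COCOc1cc(OCOC)cc(F)c1 | intermediate
12 | 2-bromo-1-fluoro-3,5-bis(methoxymethoxy)benzene | Brc1c(F)cc(OCOC)cc1OCOC | intermediate
13 | ethyl 2-[2-fluoro-4,6-bis(methoxymethoxy)phenyl]acetate | CCOC(=O)Cc1c(F)cc(OCOC)cc1OCOC | intermediate
14 | 2-[2-fluoro-4,6-bis(methoxymethoxy)phenyl]acetic acid | OC(=O)Cc1c(F)cc(OCOC)cc1OCOC | intermediate
15 | allylic arylacetate ester: (1R)-2-[(1S,3R)-3-(2,2-dimethoxyethyl)-2,2-dimethylcyclopropyl]-3-methylcyclopent-2-en-1-yl 2-[2-fluoro-4,6-bis(methoxymethoxy)phenyl]acetate | O=C(Cc1c(F)cc(OCOC)cc1OCOC)O[C@@H]1CCC(C)=C1[C@H]1[C@@H](CC(OC)OC)C1(C)C | intermediate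
16 | (Z)-O-trimethylsilyl ketene acetal of 15, aryl cis to OSiMe3 (not isolated) | C[Si](C)(C)O/C(=C\c1c(F)cc(OCOC)cc1OCOC)O[C@@H]1CCC(C)=C1[C@H]1[C@@H](CC(OC)OC)C1(C)C | intermediate
17 | trimethylsilyl ester of 18 (not isolated) | C[Si](C)(C)OC(=O)[C@@H](c1c(F)cc(OCOC)cc1OCOC)[C@@]1(C)CCC=C1[C@H]1[C@@H](CC(OC)OC)C1(C)C | intermediate
18 | Claisen acid: (2R)-2-[2-fluoro-4,6-bis(methoxymethoxy)phenyl]-2-[(1R)-2-[(1S,3R)-3-(2,2-dimethoxyethyl)-2,2-dimethylcyclopropyl]-1-methylcyclopent-2-en-1-yl]acetic acid (C1=C5 alkene; C7' on the ring face that carried the ester oxygen) | OC(=O)[C@@H](c1c(F)cc(OCOC)cc1OCOC)[C@@]1(C)CCC=C1[C@H]1[C@@H](CC(OC)OC)C1(C)C | intermediate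
19 | organoborane from 18, drawn as the monomeric C1–BH2 / C8'–O–BH2 form, boron on the C15 face (not isolated) | [BH2]OC[C@@H](c1c(F)cc(OCOC)cc1OCOC)[C@@]1(C)CC[C@H]([BH2])[C@H]1[C@H]1[C@@H](CC(OC)OC)C1(C)C | intermediate
20 | C8',C1-diol: C8' CH2OH; C1–OH and C5–H both on the C15 face, cyclopropyl on the C7' face; C4 and C7' as in 18 | OC[C@@H](c1c(F)cc(OCOC)cc1OCOC)[C@@]1(C)CC[C@H](O)[C@H]1[C@H]1[C@@H](CC(OC)OC)C1(C)C | intermediate
21 | C8' aldehyde of 20 (C1–OH retained) | O=C[C@@H](c1c(F)cc(OCOC)cc1OCOC)[C@@]1(C)CC[C@H](O)[C@H]1[C@H]1[C@@H](CC(OC)OC)C1(C)C | intermediate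
22 | 2-methylprop-1-enyl compound (C8'=C(CH3)2 on C7'; otherwise as 21) | CC(C)=C[C@@H](c1c(F)cc(OCOC)cc1OCOC)[C@@]1(C)CC[C@H](O)[C@H]1[C@H]1[C@@H](CC(OC)OC)C1(C)C | intermediate
23 | isobutyl compound (C7' isobutyl; C1–OH; dimethyl acetal at C9) | CC(C)C[C@@H](c1c(F)cc(OCOC)cc1OCOC)[C@@]1(C)CC[C@H](O)[C@H]1[C@H]1[C@@H](CC(OC)OC)C1(C)C | intermediate
24 | C9 aldehyde from 23 (not isolated) | CC(C)C[C@@H](c1c(F)cc(OCOC)cc1OCOC)[C@@]1(C)CC[C@H](O)[C@H]1[C@H]1[C@@H](CC=O)C1(C)C | intermediate
25 | C9 primary alcohol (C7–CH2CH2OH; C1–OH) | CC(C)C[C@@H](c1c(F)cc(OCOC)cc1OCOC)[C@@]1(C)CC[C@H](O)[C@H]1[C@H]1[C@@H](CCO)C1(C)C | intermediate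
26 | C9 iodide (C7–CH2CH2I; C1–OH) | CC(C)C[C@@H](c1c(F)cc(OCOC)cc1OCOC)[C@@]1(C)CC[C@H](O)[C@H]1[C@H]1[C@@H](CCI)C1(C)C | intermediate
27 | terminal alkyne (C7–CH2CH2C≡CH; C1–OH) | CC(C)C[C@@H](c1c(F)cc(OCOC)cc1OCOC)[C@@]1(C)CC[C@H](O)[C@H]1[C@H]1[C@@H](CCC#C)C1(C)C | intermediate
28 | C10 vinylalane with C1–O–Al(i-Bu)2 (not isolated) | CC(C)C[C@@H](c1c(F)cc(OCOC)cc1OCOC)[C@@]1(C)CC[C@H](O[Al](CC(C)C)CC(C)C)[C@H]1[C@H]1[C@@H](CCC(=C)[Al](CC(C)C)CC(C)C)C1(C)C | intermediate
29 | 2-iodoalkene alcohol (C7–CH2CH2C(I)=CH2; C1–OH on the C15 face; cyclopropyl on the C7' face) | CC(C)C[C@@H](c1c(F)cc(OCOC)cc1OCOC)[C@@]1(C)CC[C@H](O)[C@H]1[C@H]1[C@@H](CCC(I)=C)C1(C)C | intermediate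
30 | C5-epimeric C1 ketone, cyclopropyl on the C7' face (not isolated) | CC(C)C[C@@H](c1c(F)cc(OCOC)cc1OCOC)[C@@]1(C)CCC(=O)[C@H]1[C@H]1[C@@H](CCC(I)=C)C1(C)C | intermediate
31 | iodo ketone, key-step precursor: C1 cyclopentanone, cyclopropyl at C5 on the C15 face, 2-iodoalkene chain on C7, fluoroarene on C7' | CC(C)C[C@@H](c1c(F)cc(OCOC)cc1OCOC)[C@@]1(C)CCC(=O)[C@@H]1[C@H]1[C@@H](CCC(I)=C)C1(C)C | intermediate
32 | C10 vinyllithium from 31 (not isolated) | CC(C)C[C@@H](c1c(F)cc(OCOC)cc1OCOC)[C@@]1(C)CCC(=O)[C@@H]1[C@H]1[C@@H](CCC([Li])=C)C1(C)C | intermediate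
33 | lithium C1-alkoxide, cis-fused hydroazulene, O on the C7' face (not isolated) | CC(C)C[C@@H](c1c(F)cc(OCOC)cc1OCOC)[C@@]1(C)CC[C@@]2(O[Li])[C@@H]1[C@H]1[C@@H](CCC2=C)C1(C)C | intermediate
34 | potassium C1-alkoxide (not isolated) | CC(C)C[C@@H](c1c(F)cc(OCOC)cc1OCOC)[C@@]1(C)CC[C@@]2(O[K])[C@@H]1[C@H]1[C@@H](CCC2=C)C1(C)C | intermediate
35 | pentacyclic C10-methylene bis-MOM ether (key-step product): oxepane O–C1 and Ar6, cis-fused cycloheptane with exocyclic C10=C14 | CC(C)C[C@H]1c2c(OCOC)cc(OCOC)cc2O[C@]23CC[C@@]1(C)[C@H]2[C@H]1[C@@H](CCC3=C)C1(C)C | intermediate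
36 | C10-methyl pentacycle (C14 methyl syn to the ether oxygen) | CC(C)C[C@H]1c2c(OCOC)cc(OCOC)cc2O[C@]23CC[C@@]1(C)[C@H]2[C@H]1[C@@H](CC[C@@H]3C)C1(C)C | intermediate
37 | Ar3 aryllithium of 36 (not isolated) | CC(C)C[C@H]1c2c(OCOC)c([Li])c(OCOC)cc2O[C@]23CC[C@@]1(C)[C@H]2[C@H]1[C@@H](CC[C@@H]3C)C1(C)C | intermediate
38 | Ar3 monoaldehyde | CC(C)C[C@H]1c2c(OCOC)c(C=O)c(OCOC)cc2O[C@]23CC[C@@]1(C)[C@H]2[C@H]1[C@@H](CC[C@@H]3C)C1(C)C | intermediate
39 | lithium α-amino alkoxide of 38, mixture at the new carbinol carbon (not isolated) | CC(C)C[C@H]1c2c(OCOC)c(C(O[Li])N(C)CCN(C)C)c(OCOC)cc2O[C@]23CC[C@@]1(C)[C@H]2[C@H]1[C@@H](CC[C@@H]3C)C1(C)C | intermediate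
40 | Ar5 aryllithium of 39 (not isolated) | CC(C)C[C@H]1c2c(OCOC)c(C(O[Li])N(C)CCN(C)C)c(OCOC)c([Li])c2O[C@]23CC[C@@]1(C)[C@H]2[C@H]1[C@@H](CC[C@@H]3C)C1(C)C | intermediate
41 | dialdehyde bis-MOM ether (CHO at Ar3 and Ar5) | CC(C)C[C@H]1c2c(OCOC)c(C=O)c(OCOC)c(C=O)c2O[C@]23CC[C@@]1(C)[C@H]2[C@H]1[C@@H](CC[C@@H]3C)C1(C)C | intermediate
42 | CNP0189833.2: pentacyclic 3,5-diformyl-2,4-dihydroxyaryl ether of the C1 tertiary alcohol, isobutyl at C7' | CC(C)C[C@H]1c2c(O)c(C=O)c(O)c(C=O)c2O[C@]23CC[C@@]1(C)[C@H]2[C@H]1[C@@H](CC[C@@H]3C)C1(C)C | target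

Total step count: 25.
Longest linear sequence: 21 steps (steps 1–5 and 10–25); the arene branch (steps 6–9) has 4 steps.

Steps most likely to fail

1. Step 21 (proposed new method). Proton transfer from C2 or C5 to the vinyllithium, or addition of t-BuLi to the ketone, may outrun the seven-membered ring closure, or the alkoxide may not displace fluoride from the electron-rich ring in the same flask. The fallback uses known chemistry in two separate operations. Starting from 31, a Nozaki–Hiyama–Kishi cyclisation (CrCl2, catalytic NiCl2, DMSO, rt) forms a non-basic organochromium species, which avoids enolisation, and should give the C1 tertiary allylic alcohol F1. Its potassium alkoxide (KH, 18-crown-6, THF/NMP, 60–100 °C) then closes the aryl ether by a conventional intramolecular SNAr, and the route is rejoined at 35.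

2. Step 11. A boat-like transition state may compete and erode or reverse the configuration at C7'; C4 is secure because the shift is suprafacial. The fallback corrects C7' afterwards by equilibration. Starting from 15, material that emerges as the C7'-epimeric acid F2 is taken through the conditions of steps 12 and 13 to the C7'-epimeric diol F3 and the C7'-epimeric hydroxy aldehyde F4. In F4 the C7' hydrogen is benzylic and α to the formyl group, so DBU in CH2Cl2 should equilibrate F4 with 21. The two are separated, the unwanted epimer is resubmitted, and the route continues from 21.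

3. Step 22. Facial selectivity in the delivery of hydrogen to C10 may be poor, or the hindered alkene may react slowly. Starting from 35, a radical hydrogen-atom-transfer hydrogenation (Mn(dpm)3, PhSiH3, t-BuOOH, i-PrOH, rt) reduces the alkene through a tertiary C10 radical, under product-stability control instead of catalyst-approach control. It returns to the route at 36, and no new compound is involved.

Further compounds

F1 | step 21 | C1 tertiary allylic alcohol (cis-fused hydroazulenol, fluoroarene intact) | CC(C)C[C@@H](c1c(F)cc(OCOC)cc1OCOC)[C@@]1(C)CC[C@@]2(O)[C@@H]1[C@H]1[C@@H](CCC2=C)C1(C)C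
F2 | step 11 | C7'-epimeric acid (C7' epimer of 18) | OC(=O)[C@H](c1c(F)cc(OCOC)cc1OCOC)[C@@]1(C)CCC=C1[C@H]1[C@@H](CC(OC)OC)C1(C)C
F3 | step 11 | C7'-epimeric diol (C7' epimer of 20) | OC[C@H](c1c(F)cc(OCOC)cc1OCOC)[C@@]1(C)CC[C@H](O)[C@H]1[C@H]1[C@@H](CC(OC)OC)C1(C)C
F4 | step 11 | C7'-epimeric hydroxy aldehyde (C7' epimer of 21) | O=C[C@H](c1c(F)cc(OCOC)cc1OCOC)[C@@]1(C)CC[C@H](O)[C@H]1[C@H]1[C@@H](CC(OC)OC)C1(C)C
F0 | step 22 | none | none
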